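Its constants were drawn at random within sensible limits; no experiment stands behind them.

The intermediate was the species I had to follow: substrate makes it on the catalyst, and coupling partner clears it on the same catalyst.

all flasks: substrate 37 mM; protic impurity 3.70 mM; catalyst 2.0 mM

| run | coupling partner | remark | time |
|---|---|---|---|
| blue | 74.0 mM | one stirred flow tank at steady state, fed with the mixture as stated, mean residence time 8.0 min |  |
| grey | 74.0 mM (fed, over 6.40 min) | a stirred flask in which coupling partner is dosed at a steady rate over 6.40 min without added volume, worked up at 8.0 min | 8.0 min |
| green | 74.0 mM | a closed flask charged with all of it at once and left for 8.0 min | 8.0 min |
| violet | 74.0 mM | one stirred flow tank at steady state, fed with the mixture as stated, mean residence time 40.0 min |  |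

    coupling partner + protic impurity → quenched reagent (k1 = 6.2 /M/s)
    substrate + catalyst → catalyst + intermediate (k2 = 3.9 /M/s)
    substrate + product ⇌ idle adduct, settled at all times (K3 = 10 /M)
    coupling partner + catalyst + intermediate → catalyst + product (k4 = 62 /M²/s)

* the set-up with the highest amount of intermediate at the outlet or at the end, in percent of the substrate put in ("none" if the first two lie within 2 percentage points) (blue / grey / green / violet / none)
* amount of intermediate at the outlet or at the end, in percent of the substrate put in, blue
* amount of intermediate at the outlet or at the end, in percent of the substrate put in, grey
* amount of intermediate at the outlet or at the end, in percent of the substrate put in, green
* amount of intermediate at the outlet or at the end, in percent of the substrate put in, violet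

- percentages count the substrate that a species holds: one idle adduct counts as two
- product is meant together with its idle adduct
- the stated concentrations are those of everything mixed, before any reaction; amounts are the same in each set-up
- the feed brings no volume worth counting
- in an amount of product, one idle adduct counts as one product
- run time (grey): 8.0 min

The catalyst comes back from both of its steps, so I held it at its charge. That turned the three-body clearing of the intermediate into a pseudo-first-order loss, whose constant moves with the free coupling partner. In green, the partner's half-life by quenching, with the protic impurity held at its charge, was 0.50 min, much shorter than the run of 8.0 min, so I took the protic impurity as paid for early and counted 70.3 mM of partner as free. From this I defined the clearing half-life 1.33 min: ln(2) divided by the clearing constant, catalyst times free partner. The substrate's making half-life came to 1.48 min, longer than the clearing half-life.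

Then I set grey beside green, its neighbour with the same charges. In green the partner is present from the start, which allows 6.02 clearing half-lives. In grey the steady dose arrives on average at 3.20 min, which leaves 4.80 min and 3.62 half-lives. I expected grey to end higher because its clearing time is shorter. Two first-order steps in series, run as a rough shortcut over those times, gave me 20.9% for grey and 7.21% for green. But each product takes one partner, and full conversion would leave 33.3 mM, less than I had assumed. So I took both figures as probably too low and committed to the order, grey above green.

The forecast, “stepping by hand with 1-minute midpoints” for green, named grey as best, with 21.8% for grey, 19.2% for blue, 14.4% for green and 7.5% for violet. The simulation gave grey as best, with 22.0% for grey, 19.2% for blue, 14.5% for green and 7.50% for violet.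

In grey at 8.00 min, the partner stood at 57.7% of its charge, so the clearing half-life had stretched to 2.18 min, longer than the substrate's making half-life of 1.5 min, and the intermediate stood at 22.0%. In the neighbour, the same flask as grey with 3.4 mM of catalyst, the partner left was 50% of its charge, the clearing half-life reckoned the same way was 1.48 min, and the intermediate stood at 9.81%.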